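**Retrosynthetic overview**

- Numbering: O1, C2 (C=O), C3, C3a, C4 (CMe2), C5, C6 (CH–O), C7, C7a (C–Me, bonded to O1). The target is the palmitate of (−)-loliolide, (6S,7aR).
- Backwards, the C6–O ester is cut first (palmitoyl chloride), then the C3=C3a alkene (selenoxide elimination from the saturated cis-fused lactone). The strategy rests on the next bond, C4–C3a, which joins the gem-dimethyl quaternary carbon of the cyclohexane ring to the β-carbon of the butenolide ring, itself next to quaternary C7a. It is cut as a tertiary-radical conjugate addition started by hydrogen-atom transfer to an isopropenyl group.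
- Ring order: the butenolide first (O1–C2 and C3=C3a in one operation from an α-hydroxy aldehyde and Ph3P=C=C=O), the cyclohexane second (key step).
- Stereocentres: C7a is the quaternary carbinol carbon of (S)-2-methylglycidol, carried through unchanged. C6 is set by catalyst-controlled methallylation of the butenolide aldehyde, which also forms C5–C6.

Key step: step 6

Remark: (S)-2-methylglycidol and vinylmagnesium bromide (THF solution) are taken as commercial, and the (S)-BINOL/Ti(OiPr)4 catalyst is assumed to deliver the methallyl group to the Si face of aldehyde 8 as it does with simple aldehydes.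

**Step 1**
Reactants: 1 (S)-2-methylglycidol; 2 vinylmagnesium bromide
Product: 3 (R)-2-methylpent-4-ene-1,2-diol
Conditions: 2 (3.0 equiv), CuI (10 mol %), THF, −30 → 0 °C; aq NH4Cl
Reagents that add atoms: none
Why: After the first equivalent has deprotonated the hydroxyl, copper-catalysed Grignard opening of the 2,2-disubstituted epoxide by SN2 attack at its unsubstituted CH2 (the future C7) forms C7–C6 and leaves the quaternary carbinol carbon, the future C7a, untouched because none of its bonds is broken.

**Step 2**
Reactants: 3 (R)-2-methylpent-4-ene-1,2-diol; 4 (triphenylphosphoranylidene)ketene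
Product: 7 (R)-5-allyl-5-methylfuran-2(5H)-one, via (R)-2-hydroxy-2-methylpent-4-enal 5 (not isolated), via acyl ylide ester 6 (not isolated)
Conditions: SO3·pyridine (3 equiv), DMSO, i-Pr2NEt, CH2Cl2, 0 °C; aqueous work-up, solvent exchange to PhMe without concentrating to dryness; then 4 (1.2 equiv), PhMe, 0.05 M, 80 °C
Reagents that add atoms: none
Why: Parikh–Doering oxidation can only touch the primary alcohol (the tertiary one has no carbinol hydrogen), and the tertiary hydroxyl of 5 then adds across the C=C bond of the ketenylidene ylide to give the ester-stabilised ylide 6, whose intramolecular Wittig reaction with the neighbouring aldehyde closes the butenolide with the cis C3=C3a alkene enforced by the five-membered ring (Bestmann domino addition–Wittig olefination), C7a remaining untouched.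

**Step 3**
Reactants: 7 (R)-5-allyl-5-methylfuran-2(5H)-one
Product: 8 (R)-2-(2-methyl-5-oxo-2,5-dihydrofuran-2-yl)acetaldehyde
Conditions: O3, CH2Cl2, −78 °C, stopped at the end point of the indicator Sudan Red 7B; then PPh3, −78 °C → rt
Reagents that add atoms: ozone, [O-][O+]=O
Why: Electrophilic ozone attacks the electron-rich monosubstituted alkene much faster than the electron-poor conjugated C3=C3a bond, so ozonolysis run to an indicator end point with reductive work-up should give the aldehyde carbon that becomes C6 without touching the butenolide or C7a.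

**Step 4**
Reactants: 8 (R)-2-(2-methyl-5-oxo-2,5-dihydrofuran-2-yl)acetaldehyde; 9 tributyl(2-methylallyl)stannane
Product: 10 (R)-5-[(S)-2-hydroxy-4-methylpent-4-en-1-yl]-5-methylfuran-2(5H)-one
Conditions: (S)-BINOL (20 mol %), Ti(OiPr)4 (10 mol %), 4 Å MS, CH2Cl2, reflux 1 h; then 8 and 9 (1.5 equiv), −20 °C; sat. aq NaHCO3
Reagents that add atoms: none
Why: In the Keck asymmetric methallylation the chiral Lewis acid formed from (S)-BINOL and Ti(OiPr)4 activates the aldehyde and directs the allylstannane (SE2′, open transition state) to its Si face, which for this substrate gives the (S)-carbinol at C6 under catalyst control, the remote quaternary C7a exerting little bias, and forms C5–C6 with the 1,1-disubstituted alkene already in place.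

**Step 5**
Reactants: 10 (R)-5-[(S)-2-hydroxy-4-methylpent-4-en-1-yl]-5-methylfuran-2(5H)-one
Product: 11 (R)-5-{(S)-2-[(tert-butyldimethylsilyl)oxy]-4-methylpent-4-en-1-yl}-5-methylfuran-2(5H)-one
Conditions: TBSCl, imidazole, DMF, rt
Reagents that add atoms: tert-butyldimethylsilyl chloride, CC(C)(C)[Si](C)(C)Cl
Why: Imidazole-assisted silylation of the secondary alcohol gives an ether that should withstand the radical step, LDA and the selenoxide oxidation, with C6 unchanged.

**Step 6**
Reactants: 11 (R)-5-{(S)-2-[(tert-butyldimethylsilyl)oxy]-4-methylpent-4-en-1-yl}-5-methylfuran-2(5H)-one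
Product: 14 (3aS,6S,7aR)-6-[(tert-butyldimethylsilyl)oxy]-4,4,7a-trimethylhexahydrobenzofuran-2(3H)-one, via tertiary C4 radical 12 (not isolated), via cyclised C3 radical 13 (not isolated)
Conditions: Fe(acac)3 (30 mol %), PhSiH3 (2.5 equiv, added slowly), EtOH/ethylene glycol (5:1), 0.02 M, 60 °C, Ar
Reagents that add atoms: none
Why: An iron hydride generated from Fe(acac)3 and PhSiH3 in ethanol transfers a hydrogen atom to the terminal CH2 of the electron-rich 1,1-disubstituted alkene (Markovnikov hydrogen-atom transfer) to give the nucleophilic tertiary C4 radical 12, which adds to the electron-poor β-carbon C3a of the butenolide; the α-acyl radical 13 is then reduced by divalent iron and protonated by the solvent, which is the iron-hydride reductive olefin coupling (a Giese-type radical conjugate addition) run intramolecularly. The cyclohexane closes in the 6-exo-trig mode (C4, C5, C6, C7, C7a and C3a in the ring, C3 outside) through a chair-like transition state with the C6 silyloxy group equatorial. The only new stereocentre, C3a, is fixed by the four-atom tether from quaternary C7a, which can bring C4 only to the butenolide face that carries C7, so the ring fusion must be cis (3aS) and the C3a hydrogen ends up on the face of the C7a methyl group. Chemoselectivity (hydrogen atom to the isolated alkene, not the conjugated one) follows from the preference of the metal hydride for electron-rich alkenes, and regioselectivity (attack at C3a, not C3) from radical polarity and from 6-exo closure being favoured over 7-endo. The early transition state of a radical addition should tolerate joining quaternary C4 to a carbon next to quaternary C7a, and slow addition of the silane keeps premature reduction of 12 in check.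

**Step 7**
Reactants: 14 (3aS,6S,7aR)-6-[(tert-butyldimethylsilyl)oxy]-4,4,7a-trimethylhexahydrobenzofuran-2(3H)-one
Product: 16 (3R,3aS,6S,7aR)-6-[(tert-butyldimethylsilyl)oxy]-4,4,7a-trimethyl-3-(phenylselanyl)hexahydrobenzofuran-2(3H)-one, via lithium enolate 15 (not isolated)
Conditions: LDA (1.15 equiv), THF, −78 °C; then PhSeCl, THF, −78 °C
Reagents that add atoms: phenylselenenyl chloride, Cl[Se]c1ccccc1
Why: Kinetic deprotonation at C3 (the only α-position) and selenenylation of the lithium enolate from the convex face of the cis-fused bicycle, away from quaternary C4 on the concave face, should place selenium cis to the C3a hydrogen (3R).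

**Step 8**
Reactants: 16 (3R,3aS,6S,7aR)-6-[(tert-butyldimethylsilyl)oxy]-4,4,7a-trimethyl-3-(phenylselanyl)hexahydrobenzofuran-2(3H)-one
Product: 18 (6S,7aR)-6-[(tert-butyldimethylsilyl)oxy]-4,4,7a-trimethyl-5,6,7,7a-tetrahydrobenzofuran-2(4H)-one, via selenoxide 17 (not isolated)
Conditions: 30% aq H2O2, pyridine, CH2Cl2, 0 °C → rt
Reagents that add atoms: none
Why: Oxidation to the selenoxide is followed by spontaneous syn-elimination (selenoxide Ei elimination) with the only β-hydrogen, the cis C3a–H, which re-forms the C3=C3a alkene in conjugation with the lactone and removes the C3 and C3a stereocentres.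

**Step 9**
Reactants: 18 (6S,7aR)-6-[(tert-butyldimethylsilyl)oxy]-4,4,7a-trimethyl-5,6,7,7a-tetrahydrobenzofuran-2(4H)-one
Product: 19 (−)-loliolide [(6S,7aR)-6-hydroxy-4,4,7a-trimethyl-5,6,7,7a-tetrahydrobenzofuran-2(4H)-one]
Conditions: HF·pyridine, THF/pyridine, 0 °C → rt
Reagents that add atoms: none
Why: Fluoride-driven cleavage of the Si–O bond under buffered conditions frees the C6 alcohol with retention, and the butenolide is stable to HF·pyridine.

**Step 10**
Reactants: 19 (−)-loliolide; 20 palmitoyl chloride
Product: 21 (−)-3-O-palmitoylloliolide [(6S,7aR)-4,4,7a-trimethyl-2-oxo-2,4,5,6,7,7a-hexahydrobenzofuran-6-yl hexadecanoate]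
Conditions: 20 (1.3 equiv), Et3N, DMAP (cat.), CH2Cl2, 0 °C → rt
Reagents that add atoms: none
Why: DMAP-catalysed acylation (nucleophilic catalysis through the acylpyridinium salt) esterifies the secondary C6 alcohol without touching its C–O bond, so the (6S,7aR) configuration is retained.

**Compound list**

1 | (S)-2-methylglycidol, [(2S)-2-methyloxiran-2-yl]methanol | C[C@]1(CO)CO1 | starting material
2 | vinylmagnesium bromide | C=C[Mg]Br | starting material
3 | (R)-2-methylpent-4-ene-1,2-diol | C=CC[C@@](C)(O)CO | intermediate
4 | (triphenylphosphoranylidene)ketene (Bestmann ylide) | O=C=C=P(c1ccccc1)(c1ccccc1)c1ccccc1 | starting material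
5 | (R)-2-hydroxy-2-methylpent-4-enal | C=CC[C@@](C)(O)C=O | intermediate (not isolated)
6 | acyl ylide ester, (R)-2-methyl-1-oxopent-4-en-2-yl (triphenylphosphoranylidene)acetate | C=CC[C@@](C)(OC(=O)C=P(c1ccccc1)(c1ccccc1)c1ccccc1)C=O | intermediate (not isolated)
7 | (R)-5-allyl-5-methylfuran-2(5H)-one | C=CC[C@@]1(C)OC(=O)C=C1 | intermediate
8 | (R)-2-(2-methyl-5-oxo-2,5-dihydrofuran-2-yl)acetaldehyde | O=CC[C@@]1(C)OC(=O)C=C1 | intermediate
9 | tributyl(2-methylallyl)stannane | CCCC[Sn](CCCC)(CCCC)CC(C)=C | starting material
10 | (R)-5-[(S)-2-hydroxy-4-methylpent-4-en-1-yl]-5-methylfuran-2(5H)-one | C=C(C)C[C@H](O)C[C@@]1(C)OC(=O)C=C1 | intermediate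
11 | (R)-5-{(S)-2-[(tert-butyldimethylsilyl)oxy]-4-methylpent-4-en-1-yl}-5-methylfuran-2(5H)-one | C=C(C)C[C@H](O[Si](C)(C)C(C)(C)C)C[C@@]1(C)OC(=O)C=C1 | intermediate (key-step precursor)
12 | tertiary C4 radical from hydrogen-atom transfer to 11 | C[C](C)C[C@H](O[Si](C)(C)C(C)(C)C)C[C@@]1(C)OC(=O)C=C1 | intermediate (not isolated)
13 | cyclised C3 (α-lactone) radical | CC(C)(C)[Si](C)(C)O[C@H]1CC(C)(C)[C@@H]2[CH]C(=O)O[C@]2(C)C1 | intermediate (not isolated)
14 | (3aS,6S,7aR)-6-[(tert-butyldimethylsilyl)oxy]-4,4,7a-trimethylhexahydrobenzofuran-2(3H)-one | CC(C)(C)[Si](C)(C)O[C@H]1CC(C)(C)[C@@H]2CC(=O)O[C@]2(C)C1 | intermediate (key-step product)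
15 | lithium enolate of 14 | CC(C)(C)[Si](C)(C)O[C@H]1CC(C)(C)[C@@H]2C=C(O[Li])O[C@]2(C)C1 | intermediate (not isolated)
16 | (3R,3aS,6S,7aR)-6-[(tert-butyldimethylsilyl)oxy]-4,4,7a-trimethyl-3-(phenylselanyl)hexahydrobenzofuran-2(3H)-one | CC(C)(C)[Si](C)(C)O[C@H]1CC(C)(C)[C@@H]2[C@@H]([Se]c3ccccc3)C(=O)O[C@]2(C)C1 | intermediate
17 | selenoxide of 16 | CC(C)(C)[Si](C)(C)O[C@H]1CC(C)(C)[C@@H]2[C@@H]([Se](=O)c3ccccc3)C(=O)O[C@]2(C)C1 | intermediate (not isolated)
18 | (6S,7aR)-6-[(tert-butyldimethylsilyl)oxy]-4,4,7a-trimethyl-5,6,7,7a-tetrahydrobenzofuran-2(4H)-one | CC(C)(C)[Si](C)(C)O[C@H]1CC(C)(C)C2=CC(=O)O[C@]2(C)C1 | intermediate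
19 | (−)-loliolide, (6S,7aR)-6-hydroxy-4,4,7a-trimethyl-5,6,7,7a-tetrahydrobenzofuran-2(4H)-one | O[C@H]1CC(C)(C)C2=CC(=O)O[C@]2(C)C1 | intermediate
20 | palmitoyl chloride | CCCCCCCCCCCCCCCC(=O)Cl | starting material
21 | (−)-3-O-palmitoylloliolide | CCCCCCCCCCCCCCCC(=O)O[C@H]1CC(C)(C)C2=CC(=O)O[C@]2(C)C1 | target

**Step count:** 10 steps in total; longest linear sequence 10 steps (from 1).

**Steps most likely to fail**

Step 6 (key step). The tertiary radical may be reduced before it cyclises (net hydrogenation of the isopropenyl group), or the hydride may attack the butenolide. The fallback generates the same radical with no hydride present. It sets out from 11 and returns at 14. Mukaiyama hydration of the isolated alkene (Co(acac)2, PhSiH3, O2, i-PrOH, reductive work-up; the radical is trapped by O2 faster than it can cyclise) would give the tertiary alcohol (R)-5-{(S)-2-[(tert-butyldimethylsilyl)oxy]-4-hydroxy-4-methylpentyl}-5-methylfuran-2(5H)-one F1. Acylation with methyl chlorooxoacetate (Et3N, DMAP, CH2Cl2) would give the methyl oxalate of the tertiary alcohol F2. CsOH (1 equiv, THF/H2O, rt), which attacks the far more electrophilic oxalate ester in preference to the lactone, would give the cesium oxalate F3. Blue-light irradiation with Ir[dF(CF3)ppy]2(dtbbpy)PF6 (1 mol %) in DME/DMF with water would oxidise the carboxylate, expel two molecules of CO2 and release radical 12, which should close 6-exo to 13 and, after reduction and protonation, give 14 (decarboxylative photoredox Giese addition of a tertiary alcohol oxalate).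

Step 4. The lactone carboxylate may be lost from aldehyde 8 by β-elimination (retro-oxa-Michael opening) during the long Lewis-acid-catalysed reaction, or catalyst control of the aldehyde face may be incomplete. The fallback forms C5–C6 before the butenolide exists, on an aldehyde whose β-oxygen is an acetal oxygen that cannot leave, and uses a stoichiometric chiral allylborane that reacts within hours at −78 °C. It sets out from 3 and returns at 11. Diol 3 with 2,2-dimethoxypropane and PPTS in CH2Cl2 would give the acetonide (R)-4-allyl-2,2,4-trimethyl-1,3-dioxolane F4, and ozonolysis (O3, CH2Cl2, −78 °C; then PPh3) the aldehyde (R)-2-(2,2,4-trimethyl-1,3-dioxolan-4-yl)acetaldehyde F5. B-(2-methylallyl)diisopinocampheylborane, made from (−)-B-methoxydiisopinocampheylborane (derived from (+)-α-pinene) and 2-methylallylmagnesium chloride in Et2O, adds to the Si face of aldehydes at −78 °C (Brown methallylation; NaOH/H2O2 work-up, which the acetonide tolerates). It should give (S)-4-methyl-1-[(R)-2,2,4-trimethyl-1,3-dioxolan-4-yl]pent-4-en-2-ol F6. TBSCl and imidazole in DMF would give the silyl ether tert-butyldimethyl({(S)-4-methyl-1-[(R)-2,2,4-trimethyl-1,3-dioxolan-4-yl]pent-4-en-2-yl}oxy)silane F7. CuCl2·2H2O in MeCN at 0 °C should remove the acetonide without touching the secondary silyl ether and give (2R,4S)-4-[(tert-butyldimethylsilyl)oxy]-2,6-dimethylhept-6-ene-1,2-diol F8. Parikh–Doering oxidation (SO3·pyridine, DMSO, i-Pr2NEt) of the primary alcohol would give (2R,4S)-4-[(tert-butyldimethylsilyl)oxy]-2-hydroxy-2,6-dimethylhept-6-enal F9. Ylide 4 in toluene at 80 °C would then close the butenolide through the acyl ylide ester of this aldehyde F10 (not isolated) and give 11.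

Step 2. The hindered tertiary hydroxyl of 5 may add too slowly to the cumulated ylide, so that the aldehyde is lost to intermolecular Wittig reaction or self-condensation. The fallback reverses the order of the two bond formations: the alkene is made first by an intermolecular Z-selective olefination and the ester C–O bond second by lactonisation. It sets out from 5 and returns at 7. Still–Gennari olefination of 5 [methyl bis(2,2,2-trifluoroethyl)phosphonoacetate, KHMDS, 18-crown-6, THF, −78 °C] would give methyl (2Z,4R)-4-hydroxy-4-methylhepta-2,6-dienoate F11. In this ester the hydroxyl sits cis to the ester group, so it should close to 7 on warming or with PPTS in toluene at 50 °C.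

**Further compounds**

F1 | step 6 | (R)-5-{(S)-2-[(tert-butyldimethylsilyl)oxy]-4-hydroxy-4-methylpentyl}-5-methylfuran-2(5H)-one | CC(C)(O)C[C@H](O[Si](C)(C)C(C)(C)C)C[C@@]1(C)OC(=O)C=C1
F2 | step 6 | methyl oxalate of F1 | COC(=O)C(=O)OC(C)(C)C[C@H](O[Si](C)(C)C(C)(C)C)C[C@@]1(C)OC(=O)C=C1
F3 | step 6 | cesium oxalate of F1 | [Cs+].[O-]C(=O)C(=O)OC(C)(C)C[C@H](O[Si](C)(C)C(C)(C)C)C[C@@]1(C)OC(=O)C=C1
F4 | step 4 | (R)-4-allyl-2,2,4-trimethyl-1,3-dioxolane | C=CC[C@]1(C)COC(C)(C)O1
F5 | step 4 | (R)-2-(2,2,4-trimethyl-1,3-dioxolan-4-yl)acetaldehyde | O=CC[C@]1(C)COC(C)(C)O1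
F6 | step 4 | (S)-4-methyl-1-[(R)-2,2,4-trimethyl-1,3-dioxolan-4-yl]pent-4-en-2-ol | C=C(C)C[C@H](O)C[C@]1(C)COC(C)(C)O1
F7 | step 4 | tert-butyldimethyl({(S)-4-methyl-1-[(R)-2,2,4-trimethyl-1,3-dioxolan-4-yl]pent-4-en-2-yl}oxy)silane | C=C(C)C[C@H](O[Si](C)(C)C(C)(C)C)C[C@]1(C)COC(C)(C)O1
F8 | step 4 | (2R,4S)-4-[(tert-butyldimethylsilyl)oxy]-2,6-dimethylhept-6-ene-1,2-diol | C=C(C)C[C@H](O[Si](C)(C)C(C)(C)C)C[C@@](C)(O)CO
F9 | step 4 | (2R,4S)-4-[(tert-butyldimethylsilyl)oxy]-2-hydroxy-2,6-dimethylhept-6-enal | C=C(C)C[C@H](O[Si](C)(C)C(C)(C)C)C[C@@](C)(O)C=O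
F10 | step 4 | acyl ylide ester of F9 | C=C(C)C[C@H](O[Si](C)(C)C(C)(C)C)C[C@@](C)(OC(=O)C=P(c1ccccc1)(c1ccccc1)c1ccccc1)C=O
F11 | step 2 | methyl (2Z,4R)-4-hydroxy-4-methylhepta-2,6-dienoate | C=CC[C@@](C)(O)/C=C\C(=O)OC
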